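## Retrosynthetic overview
1. Target 7 ⇒ quercetin 3-sulfate 5. Two O–S disconnections at O7 and O4', the two phenols that carbodiimide-activated hydrogen sulfate takes first. This is done last.
2. 5 ⇒ luteolin tetraacetate 2. This is the key disconnection, the C3–O bond: C3–H of the flavone becomes C3–OSO3− in one operation with a trivalent-iodine sulfate (new step).
3. 2 ⇒ luteolin 1 by peracetylation, which removes every oxidisable phenol and deactivates rings A and B.
4. No ring is built. Rings A, C and B all come intact from luteolin, a bulk plant flavone.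

Assumption: the target has no stereocentre, so there is no enantiomer to control. The SMILES shows the free tris(hydrogen sulfate), so sulfates are carried as Bu4N+ salts and the acid form is released only in the last work-up. It should be kept cold and used or neutralised at once.

## Route

Step 1
Reactants: 1 luteolin
Product: 2 luteolin tetraacetate (3',4',5,7-tetraacetoxyflavone)
Conditions: Ac2O (8 equiv), 4-(dimethylamino)pyridine (5 mol %), pyridine, 25 °C, 12 h; pour into ice water, filter, recrystallise (EtOH)
Reagents that add atoms: acetic anhydride, CC(=O)OC(C)=O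
Why: Nucleophile-catalysed O-acylation (esterification) caps all four phenols, the chelated 5-OH included, so no O–H is left to be oxidised and rings A and B become poor nucleophiles for step 2; no stereocentre is formed.

Step 2 (key step)
Reactants: 2 luteolin tetraacetate
Product: 5 tetrabutylammonium quercetin 3-sulfate, via alkenyl-λ3-iodane 3 (not isolated), via tetraacetate 3-sulfate salt 4 (not isolated)
Conditions: PhIO (1.5 equiv), Bu4NHSO4 (2.5 equiv), 3 Å molecular sieves, MeCN/(CF3)2CHOH 4:1, 0 to 40 °C, 12 h; Me2S, 0 °C; evaporate; saturated NH3 in MeOH, 0 °C, argon, 2 h; LH-20 gel (MeOH)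
Reagents that add atoms: tetrabutylammonium hydrogen sulfate, CCCC[N+](CCCC)(CCCC)CCCC.OS(=O)(=O)[O-]; iodosylbenzene, O=Ic1ccccc1 (its PhI unit is carried only in intermediate 3)
Why: Proposed new method: PhIO and HSO4− condense to PhI(OH)OSO3−, which on loss of water to the sieves is the phenyliodosyl sulfate zwitterion; its trivalent iodine is attacked by C3, the only enol-ether carbon of 2 because all arene oxygens are acylated; the O1- and aryl-stabilised C2 oxocarbenium ion loses H-3 to give iodane 3; ligand coupling on iodine then forges the C3–O bond with PhI as leaving group and gives the sulfate monoester 4 directly (an equivalent path is sulfate addition at C2, displacement of PhI to a 2,3-cyclic sulfate, and E1 opening at the ketal carbon); the closest known reaction types are the Koser-type alpha-sulfonyloxylation of ketones and enol ethers with PhI(OH)OTs and the conversion of simple alkenes into cyclic sulfates by phenyliodosyl sulfate; ammonolysis then removes the four aryl acetates while the sulfate monoester anion is inert to base; no stereocentre is formed.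

Step 3
Reactants: 5 tetrabutylammonium quercetin 3-sulfate
Product: 7 quercetin 3,4',7-tris(hydrogen sulfate), via tris(tetrabutylammonium) trisulfate 6 (not isolated)
Conditions: Bu4NHSO4 (3 equiv), CyN=C=NCy (dicyclohexylcarbodiimide, 10 equiv), pyridine, 4 °C, 72 h; filter, LH-20 gel (MeOH); eluate straight through sulfonated polystyrene resin (H+ form), H2O/MeOH, 0 °C; freeze-dry
Reagents that add atoms: tetrabutylammonium hydrogen sulfate, CCCC[N+](CCCC)(CCCC)CCCC.OS(=O)(=O)[O-]
Why: Carbodiimide-mediated dehydrative sulfation takes flavonoid phenols in order of acidity, so 7-OH and 4'-OH react while the chelated 5-OH stays free, and the 3'-OH is shielded sterically and electrostatically by the new 4'-sulfate; cold cation exchange then gives the acid form, and no stereocentre is involved.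

## Compound list
1 | luteolin (3',4',5,7-tetrahydroxyflavone) | O=c1cc(-c2ccc(O)c(O)c2)oc2cc(O)cc(O)c12 | starting material
2 | luteolin tetraacetate (3',4',5,7-tetraacetoxyflavone) | O=c1cc(-c2ccc(OC(C)=O)c(OC(C)=O)c2)oc2cc(OC(C)=O)cc(OC(C)=O)c12 | intermediate
3 | tetrabutylammonium (3',4',5,7-tetraacetoxyflavon-3-yl)(phenyl)-λ3-iodanyl sulfate | O=c1c(I(c3ccccc3)OS(=O)(=O)[O-])c(-c2ccc(OC(C)=O)c(OC(C)=O)c2)oc2cc(OC(C)=O)cc(OC(C)=O)c12.CCCC[N+](CCCC)(CCCC)CCCC | intermediate
4 | tetrabutylammonium 3',4',5,7-tetra-O-acetylquercetin 3-sulfate | O=c1c(OS(=O)(=O)[O-])c(-c2ccc(OC(C)=O)c(OC(C)=O)c2)oc2cc(OC(C)=O)cc(OC(C)=O)c12.CCCC[N+](CCCC)(CCCC)CCCC | intermediate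
5 | tetrabutylammonium quercetin 3-sulfate | O=c1c(OS(=O)(=O)[O-])c(-c2ccc(O)c(O)c2)oc2cc(O)cc(O)c12.CCCC[N+](CCCC)(CCCC)CCCC | intermediate
6 | tris(tetrabutylammonium) quercetin 3,4',7-trisulfate | O=c1c(OS(=O)(=O)[O-])c(-c2ccc(OS(=O)(=O)[O-])c(O)c2)oc2cc(OS(=O)(=O)[O-])cc(O)c12.CCCC[N+](CCCC)(CCCC)CCCC.CCCC[N+](CCCC)(CCCC)CCCC.CCCC[N+](CCCC)(CCCC)CCCC | intermediate
7 | quercetin 3,4',7-tris(hydrogen sulfate), achiral | O=c1c(OS(=O)(=O)O)c(-c2ccc(OS(=O)(=O)O)c(O)c2)oc2cc(OS(=O)(=O)O)cc(O)c12 | target

## Step count and risks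
Total step count: 3. Longest linear sequence: 3.

**Step 2 (the proposed new step, highest risk).**
- C3 of the electron-poor tetraacetate may be too weak a nucleophile for the iodane.
- Water or the fluoroalcohol may capture the cation in place of sulfate.
- The C2 aryl group may migrate to C3 as PhI leaves.

The fallback uses known chemistry and sets out from 2. Dimethyldioxirane in acetone/CH2Cl2 at 0 °C epoxidises the C2=C3 enol-ether bond to give racemic 2,3-epoxy-3',4',5,7-tetraacetoxyflavanone F1. A trace of p-toluenesulfonic acid or silica isomerises it to 3',4',5,7-tetra-O-acetylquercetin F2. Its only free hydroxyl is sulfated with Bu4NHSO4 and dicyclohexylcarbodiimide in pyridine. This comes back to the route at 4, which is ammonolysed as in step 2.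

**Step 3.**
- With the 3-sulfate twisting ring B, the 4' versus 3' preference may erode.
- Under- or over-sulfated ionic regioisomers are hard to separate.

The fallback sets out from 5 and switches to protected sulfate diesters. 2,2,2-Trichloroethyl chlorosulfate (2.1 equiv), Et3N and 4-(dimethylamino)pyridine in THF at 0 °C give tetrabutylammonium quercetin 4',7-bis(2,2,2-trichloroethyl sulfate) 3-sulfate F3. This is a lipophilic ion pair that can be freed of regioisomers on silica. Zn dust and HCO2NH4 in MeOH fragment both trichloroethyl groups to give the tetrabutylammonium diammonium salt of quercetin 3,4',7-trisulfate F4. That salt goes through the same H+ resin and comes back to the route at 7.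

**Step 1 (low risk, listed because the route has only three steps).**
- A trace of uncapped chelated 5-OH would be fatal in step 2.
- Poor solubility of 2 would also be fatal in step 2.

The fallback sets out from 1 and changes the mask from acetate to carbonate. ClCO2Me and Et3N in CH2Cl2 at 0 °C give luteolin tetrakis(methyl carbonate) F5. Under the step 2 oxidation conditions this passes through tetrabutylammonium [3',4',5,7-tetrakis(methoxycarbonyloxy)flavon-3-yl](phenyl)-λ3-iodanyl sulfate F6. The product is tetrabutylammonium 3',4',5,7-tetrakis(O-methoxycarbonyl)quercetin 3-sulfate F7. Saturated NH3 in MeOH strips the carbonates, and the sequence comes back to the route at 5.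

## Further compounds
F1 | step 2 | racemic 2,3-epoxy-3',4',5,7-tetraacetoxyflavanone (cis-fused epoxide, one enantiomer drawn) | O=C1[C@@H]2O[C@]2(c2ccc(OC(C)=O)c(OC(C)=O)c2)Oc2cc(OC(C)=O)cc(OC(C)=O)c12
F2 | step 2 | 3',4',5,7-tetra-O-acetylquercetin (free 3-OH) | O=c1c(O)c(-c2ccc(OC(C)=O)c(OC(C)=O)c2)oc2cc(OC(C)=O)cc(OC(C)=O)c12
F3 | step 3 | tetrabutylammonium quercetin 4',7-bis(2,2,2-trichloroethyl sulfate) 3-sulfate | O=c1c(OS(=O)(=O)[O-])c(-c2ccc(OS(=O)(=O)OCC(Cl)(Cl)Cl)c(O)c2)oc2cc(OS(=O)(=O)OCC(Cl)(Cl)Cl)cc(O)c12.CCCC[N+](CCCC)(CCCC)CCCC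
F4 | step 3 | tetrabutylammonium diammonium quercetin 3,4',7-trisulfate | O=c1c(OS(=O)(=O)[O-])c(-c2ccc(OS(=O)(=O)[O-])c(O)c2)oc2cc(OS(=O)(=O)[O-])cc(O)c12.CCCC[N+](CCCC)(CCCC)CCCC.[NH4+].[NH4+]
F5 | step 1 | luteolin tetrakis(methyl carbonate) | O=c1cc(-c2ccc(OC(=O)OC)c(OC(=O)OC)c2)oc2cc(OC(=O)OC)cc(OC(=O)OC)c12
F6 | step 1 | tetrabutylammonium [3',4',5,7-tetrakis(methoxycarbonyloxy)flavon-3-yl](phenyl)-λ3-iodanyl sulfate | O=c1c(I(c3ccccc3)OS(=O)(=O)[O-])c(-c2ccc(OC(=O)OC)c(OC(=O)OC)c2)oc2cc(OC(=O)OC)cc(OC(=O)OC)c12.CCCC[N+](CCCC)(CCCC)CCCC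
F7 | step 1 | tetrabutylammonium 3',4',5,7-tetrakis(O-methoxycarbonyl)quercetin 3-sulfate | O=c1c(OS(=O)(=O)[O-])c(-c2ccc(OC(=O)OC)c(OC(=O)OC)c2)oc2cc(OC(=O)OC)cc(OC(=O)OC)c12.CCCC[N+](CCCC)(CCCC)CCCC
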